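**Retrosynthetic overview**

1. The target is a biaryl dimer: two identical Ar–CO–(CH2)8– tethers (ketone carbon = C1, benzylic carbon = C9) hang on a 2',3',4,5-tetrahydroxybiphenyl core. Each tether is cut at C6–C7, a bond between two plain CH2 groups, five carbons from the resorcinol ketone and three from the catechol ring. Each cut end is therefore an unstabilised primary radical available from a primary carboxylic acid, and because the two tethers are the same, one C7 keto acid serves twice.
2. Both C6–C7 bonds are made in one cell by a twofold Ni-electrocatalytic doubly decarboxylative C(sp3)–C(sp3) coupling of three components: the core bis(N-acyloxyphthalimide) and two molecules of the arm N-acyloxyphthalimide.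
3. Core: a Suzuki coupling fixes the biaryl bond (C5 of the ring whose chain is meta to the axis, C6 of the ring whose chain is ortho to it); a two-directional Wittig/hydrogenation turns both formyl groups into 3-carboxypropyl arms.
4. Arm: C2-lithiation of 1,3-dimethoxybenzene and acylation with the half-ester chloride of pimelic acid.
5. No ring is formed in the route: all four benzene rings are bought as commercial arenes. The eight phenols travel as methyl ethers and are freed last.

Key step: step 8

Remark: the target has no stereocentre, and its biaryl axis is flanked by only one OH and one CH2 group and is not configurationally stable, so the compound is achiral and the route needs no stereocontrol.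

Step 1
Reactants: 1 3-bromo-4,5-dimethoxybenzaldehyde; 2 (2-formyl-4,5-dimethoxyphenyl)boronic acid
Product: 3 2',3',4,5-tetramethoxybiphenyl-2,5'-dicarbaldehyde
Conditions: Pd(dppf)Cl2 (cat.), K3PO4, 1,4-dioxane/H2O, 80 °C
Reagents that add atoms: none
Why: Suzuki–Miyaura coupling of an aryl bromide with one ortho OMe and a boronic acid with one ortho CHO gives a di-ortho-substituted biaryl within normal scope, and the positions of Br and B fix the unsymmetrical biaryl linkage without ambiguity.

Step 2
Reactants: 3 2',3',4,5-tetramethoxybiphenyl-2,5'-dicarbaldehyde; 4 (2-carboxyethyl)triphenylphosphonium bromide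
Product: 6 (3E,3'E)-4,4'-(2',3',4,5-tetramethoxybiphenyl-2,5'-diyl)bis(but-3-enoic acid), via carboxylate ylide 5 (not isolated)
Conditions: 4 (2.5 equiv), KOtBu (5 equiv), THF, 0 °C → rt; then aq. HCl
Reagents that add atoms: none
Why: Twofold Wittig olefination with the carboxylate-bearing ylide (two equivalents of base per salt) converts both non-enolisable aldehydes into β,γ-unsaturated acids; the E isomer should predominate and the geometry is erased in step 3.

Step 3
Reactants: 6 (3E,3'E)-4,4'-(2',3',4,5-tetramethoxybiphenyl-2,5'-diyl)bis(but-3-enoic acid)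
Product: 7 4,4'-(2',3',4,5-tetramethoxybiphenyl-2,5'-diyl)dibutanoic acid
Conditions: H2 (1 atm), 10% Pd/C, EtOAc/MeOH, rt
Reagents that add atoms: none
Why: Heterogeneous catalytic hydrogenation saturates both styrenyl C=C bonds, while the aryl ethers, the biaryl and the carboxylic acids are inert.

Step 4
Reactants: 7 4,4'-(2',3',4,5-tetramethoxybiphenyl-2,5'-diyl)dibutanoic acid
Product: 8 bis(1,3-dioxoisoindolin-2-yl) 4,4'-(2',3',4,5-tetramethoxybiphenyl-2,5'-diyl)dibutanoate
Conditions: N-hydroxyphthalimide, DIC, DMAP (cat.), CH2Cl2, rt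
Reagents that add atoms: N-hydroxyphthalimide, O=C1c2ccccc2C(=O)N1O
Why: Carbodiimide (Steglich-type) esterification turns both primary acids into redox-active esters, and 7 contains no other group that reacts with the activated acid.

Step 5
Reactants: 9 1,3-dimethoxybenzene; 10 ethyl 7-chloro-7-oxoheptanoate
Product: 12 ethyl 7-(2,6-dimethoxyphenyl)-7-oxoheptanoate, via 2,6-dimethoxyphenyllithium 11 (not isolated)
Conditions: n-BuLi, THF, 0 °C → rt; then added to 10, THF, −78 °C
Reagents that add atoms: none
Why: Directed ortho-metalation at C2 between the two methoxy groups, then acylation by inverse addition to the acid chloride, which is far more electrophilic than the ethyl ester; the di-ortho-substituted ketone formed is too hindered for a second addition.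

Step 6
Reactants: 12 ethyl 7-(2,6-dimethoxyphenyl)-7-oxoheptanoate
Product: 13 7-(2,6-dimethoxyphenyl)-7-oxoheptanoic acid
Conditions: LiOH, THF/H2O, rt; then aq. HCl
Reagents that add atoms: lithium hydroxide, [Li+].[OH-]
Why: Saponification of the unhindered ethyl ester; the hindered aryl ketone is inert to aqueous hydroxide at rt.

Step 7
Reactants: 13 7-(2,6-dimethoxyphenyl)-7-oxoheptanoic acid
Product: 14 1,3-dioxoisoindolin-2-yl 7-(2,6-dimethoxyphenyl)-7-oxoheptanoate
Conditions: N-hydroxyphthalimide, DIC, DMAP (cat.), CH2Cl2, rt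
Reagents that add atoms: N-hydroxyphthalimide, O=C1c2ccccc2C(=O)N1O
Why: Carbodiimide (Steglich-type) esterification of the only acidic group gives the redox-active ester; the ketone does not interfere.

Step 8
Reactants: 8 bis(1,3-dioxoisoindolin-2-yl) 4,4'-(2',3',4,5-tetramethoxybiphenyl-2,5'-diyl)dibutanoate; 14 1,3-dioxoisoindolin-2-yl 7-(2,6-dimethoxyphenyl)-7-oxoheptanoate
Product: 15 9,9'-(2',3',4,5-tetramethoxybiphenyl-2,5'-diyl)bis[1-(2,6-dimethoxyphenyl)nonan-1-one]
Conditions: 14 (6 equiv), NiCl2·6H2O (cat.), 2,2':6',2''-terpyridine (cat.), AgNO3 (substoich.), NaI, NMP, Mg anode/RVC cathode, undivided cell, constant current, rt; dil. HCl work-up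
Reagents that add atoms: none
Why: Cathodically generated low-valent Ni(terpyridine) reduces each N-acyloxyphthalimide by single-electron transfer; the ester fragments to phthalimide anion, CO2 and a primary alkyl radical (C7 radicals on the core, C6 radicals from 14), and radical capture at nickel followed by reductive elimination from a dialkylnickel species forms the C6–C7 bond, twice, so three components are joined in one operation. The closest known reaction is the Ni-electrocatalytic doubly decarboxylative C(sp3)–C(sp3) cross-coupling of two redox-active esters with a sacrificial Mg anode, applied here to both esters of one substrate. No ring is closed and no stereocentre is formed. The step needs cross-coupling over homocoupling and no union of the two arms of 8: the excess of the cheap ester 14 biases each core radical toward the cross product, union of the two core arms would need a strained 11-membered ring bridging the biaryl, and the main by-product, the symmetrical C12 diketone from 14, is much smaller than 15 and should separate easily. It also needs chemoselective reduction, which the substrate secures because the redox-active esters are reduced far more easily than the twisted 2,6-dimethoxyaryl ketones and the electron-rich rings are inert at a cathode.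

Step 9
Reactants: 15 9,9'-(2',3',4,5-tetramethoxybiphenyl-2,5'-diyl)bis[1-(2,6-dimethoxyphenyl)nonan-1-one]
Product: 16 9,9'-(2',3',4,5-tetrahydroxybiphenyl-2,5'-diyl)bis[1-(2,6-dihydroxyphenyl)nonan-1-one] (CNP0305015.0)
Conditions: BBr3 (excess), CH2Cl2, −78 °C → rt; then MeOH, H2O (degassed)
Reagents that add atoms: none
Why: Lewis-acid ether cleavage (BBr3 O-demethylation: boron coordinates the ether oxygen, bromide attacks the methyl group) should free all eight phenols, the methoxy groups next to the ketones being helped by chelation; the ketones, the biaryl and the saturated chains are inert.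

**Compound list**

1 | 3-bromo-4,5-dimethoxybenzaldehyde | COc1cc(C=O)cc(Br)c1OC | starting material
2 | (2-formyl-4,5-dimethoxyphenyl)boronic acid | COc1cc(C=O)c(B(O)O)cc1OC | starting material
3 | 2',3',4,5-tetramethoxybiphenyl-2,5'-dicarbaldehyde | COc1cc(C=O)cc(-c2cc(OC)c(OC)cc2C=O)c1OC | intermediate
4 | (2-carboxyethyl)triphenylphosphonium bromide | OC(=O)CC[P+](c1ccccc1)(c1ccccc1)c1ccccc1.[Br-] | starting material
5 | potassium 3-(triphenylphosphoranylidene)propanoate (carboxylate ylide) | [K+].[O-]C(=O)CC=P(c1ccccc1)(c1ccccc1)c1ccccc1 | intermediate (not isolated)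
6 | (3E,3'E)-4,4'-(2',3',4,5-tetramethoxybiphenyl-2,5'-diyl)bis(but-3-enoic acid) | COc1cc(/C=C/CC(O)=O)cc(-c2cc(OC)c(OC)cc2/C=C/CC(O)=O)c1OC | intermediate
7 | 4,4'-(2',3',4,5-tetramethoxybiphenyl-2,5'-diyl)dibutanoic acid | COc1cc(CCCC(O)=O)cc(-c2cc(OC)c(OC)cc2CCCC(O)=O)c1OC | intermediate
8 | bis(1,3-dioxoisoindolin-2-yl) 4,4'-(2',3',4,5-tetramethoxybiphenyl-2,5'-diyl)dibutanoate | COc1cc(CCCC(=O)ON2C(=O)c3ccccc3C2=O)cc(-c2cc(OC)c(OC)cc2CCCC(=O)ON2C(=O)c3ccccc3C2=O)c1OC | intermediate
9 | 1,3-dimethoxybenzene | COc1cccc(OC)c1 | starting material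
10 | ethyl 7-chloro-7-oxoheptanoate | CCOC(=O)CCCCCC(Cl)=O | starting material
11 | 2,6-dimethoxyphenyllithium | [Li]c1c(OC)cccc1OC | intermediate (not isolated)
12 | ethyl 7-(2,6-dimethoxyphenyl)-7-oxoheptanoate | CCOC(=O)CCCCCC(=O)c1c(OC)cccc1OC | intermediate
13 | 7-(2,6-dimethoxyphenyl)-7-oxoheptanoic acid | OC(=O)CCCCCC(=O)c1c(OC)cccc1OC | intermediate
14 | 1,3-dioxoisoindolin-2-yl 7-(2,6-dimethoxyphenyl)-7-oxoheptanoate | COc1cccc(OC)c1C(=O)CCCCCC(=O)ON1C(=O)c2ccccc2C1=O | intermediate
15 | 9,9'-(2',3',4,5-tetramethoxybiphenyl-2,5'-diyl)bis[1-(2,6-dimethoxyphenyl)nonan-1-one] | COc1cc(CCCCCCCCC(=O)c2c(OC)cccc2OC)cc(-c2cc(OC)c(OC)cc2CCCCCCCCC(=O)c2c(OC)cccc2OC)c1OC | intermediate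
16 | 9,9'-(2',3',4,5-tetrahydroxybiphenyl-2,5'-diyl)bis[1-(2,6-dihydroxyphenyl)nonan-1-one] | O=C(CCCCCCCCc1cc(O)c(O)c(-c2cc(O)c(O)cc2CCCCCCCCC(=O)c2c(O)cccc2O)c1)c1c(O)cccc1O | target

**Step count and risks**

Total steps: 9. Longest linear sequence: 6 steps (1, 2, 3, 4, 8, 9); the arm branch (5, 6, 7) joins at step 8.

Steps most likely to fail:

Step 8. One of the two core radicals may be reduced or lose a β-hydrogen before it is coupled, and the arm ester may be used up by its own homocoupling, so that mono-coupled or truncated material builds up. The fallback forms the same two C6–C7 bonds by a two-electron alkyl–alkyl Suzuki–Miyaura coupling; it sets out from 8 and from 11 and comes back at 15. Photoredox/copper dual-catalysed decarboxylative olefination of both redox-active esters of 8 (organic photocatalyst, Cu(II) carboxylate, blue LED) should give 5-allyl-1-(2-allyl-4,5-dimethoxyphenyl)-2,3-dimethoxybenzene F1. Acylation of 11 with commercial 6-bromohexanoyl chloride (THF, −78 °C) should give 6-bromo-1-(2,6-dimethoxyphenyl)hexan-1-one F2. Hydroboration of F1 with 9-BBN (THF, rt) places boron on both terminal carbons to give the bis(B-alkyl-9-borabicyclo[3.3.1]nonane) adduct F3, which is used in the same flask for a palladium-catalysed alkyl–alkyl Suzuki coupling with F2 (Pd(OAc)2, PCy3, K3PO4·H2O, THF, rt) to give 15.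

Step 9. Ether cleavage may stop short of eightfold: the second methoxy group next to each ketone is slowed once the first has formed a boron chelate. The catechols may also oxidise in air during work-up. The fallback moves acid-labile groups onto the resorcinol rings so that BBr3 only has to cleave four ordinary catechol methyl ethers; it sets out from 10 and 8 and comes back at 16. Commercial 1,3-bis(methoxymethoxy)benzene is lithiated at C2 (n-BuLi, THF, 0 °C) to 2,6-bis(methoxymethoxy)phenyllithium F4 and acylated with 10 (−78 °C) to ethyl 7-[2,6-bis(methoxymethoxy)phenyl]-7-oxoheptanoate F5. Saponification (LiOH, THF/H2O; citric acid work-up) gives 7-[2,6-bis(methoxymethoxy)phenyl]-7-oxoheptanoic acid F6, and N-hydroxyphthalimide/DIC gives 1,3-dioxoisoindolin-2-yl 7-[2,6-bis(methoxymethoxy)phenyl]-7-oxoheptanoate F7. Twofold coupling of F7 with 8 under the step 8 conditions should give 9,9'-(2',3',4,5-tetramethoxybiphenyl-2,5'-diyl)bis{1-[2,6-bis(methoxymethoxy)phenyl]nonan-1-one} F8. Acetal cleavage (HCl, MeOH, 40 °C) gives 9,9'-(2',3',4,5-tetramethoxybiphenyl-2,5'-diyl)bis[1-(2,6-dihydroxyphenyl)nonan-1-one] F9, and BBr3 (CH2Cl2, −78 °C → 0 °C) then cleaves the four catechol methyl ethers to give 16.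

Step 5. The aryllithium may add a second time to the new ketone or attack the ethyl ester, giving carbinol and diketone by-products. The fallback replaces acylation by aldehyde addition and oxidation; it sets out from 11 and comes back at 12. Addition of 11 to commercial ethyl 7-oxoheptanoate (THF, −78 °C), where the aldehyde reacts far faster than the ester and cannot over-add, should give racemic ethyl 7-(2,6-dimethoxyphenyl)-7-hydroxyheptanoate F10. Dess–Martin oxidation (CH2Cl2, rt) removes the new stereocentre and gives 12.

**Further compounds**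

F1 | step 8 | 5-allyl-1-(2-allyl-4,5-dimethoxyphenyl)-2,3-dimethoxybenzene | COc1cc(CC=C)cc(-c2cc(OC)c(OC)cc2CC=C)c1OC
F2 | step 8 | 6-bromo-1-(2,6-dimethoxyphenyl)hexan-1-one | COc1cccc(OC)c1C(=O)CCCCCBr
F3 | step 8 | bis(B-alkyl-9-borabicyclo[3.3.1]nonane) adduct of F1 | COc1cc(CCCB2C3CCCC2CCC3)cc(-c2cc(OC)c(OC)cc2CCCB2C3CCCC2CCC3)c1OC
F4 | step 9 | 2,6-bis(methoxymethoxy)phenyllithium | [Li]c1c(OCOC)cccc1OCOC
F5 | step 9 | ethyl 7-[2,6-bis(methoxymethoxy)phenyl]-7-oxoheptanoate | CCOC(=O)CCCCCC(=O)c1c(OCOC)cccc1OCOC
F6 | step 9 | 7-[2,6-bis(methoxymethoxy)phenyl]-7-oxoheptanoic acid | OC(=O)CCCCCC(=O)c1c(OCOC)cccc1OCOC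
F7 | step 9 | 1,3-dioxoisoindolin-2-yl 7-[2,6-bis(methoxymethoxy)phenyl]-7-oxoheptanoate | COCOc1cccc(OCOC)c1C(=O)CCCCCC(=O)ON1C(=O)c2ccccc2C1=O
F8 | step 9 | 9,9'-(2',3',4,5-tetramethoxybiphenyl-2,5'-diyl)bis{1-[2,6-bis(methoxymethoxy)phenyl]nonan-1-one} | COc1cc(CCCCCCCCC(=O)c2c(OCOC)cccc2OCOC)cc(-c2cc(OC)c(OC)cc2CCCCCCCCC(=O)c2c(OCOC)cccc2OCOC)c1OC
F9 | step 9 | 9,9'-(2',3',4,5-tetramethoxybiphenyl-2,5'-diyl)bis[1-(2,6-dihydroxyphenyl)nonan-1-one] | COc1cc(CCCCCCCCC(=O)c2c(O)cccc2O)cc(-c2cc(OC)c(OC)cc2CCCCCCCCC(=O)c2c(O)cccc2O)c1OC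
F10 | step 5 | ethyl 7-(2,6-dimethoxyphenyl)-7-hydroxyheptanoate | CCOC(=O)CCCCCC(O)c1c(OC)cccc1OC
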